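**Retrosynthetic overview**
1. The target comes from its bis-MOM ether by acetal cleavage. That ether comes from a reductive Knoevenagel union (Hantzsch ester) of butyrylfilicinic acid, at its one free ring carbon, with 3-butanoyl-4-methoxy-2,6-bis(methoxymethoxy)benzaldehyde; the CH2 bridge is the former formyl carbon.
2. Butyrylfilicinic acid comes from a 3,5-dialkoxy-6,6-dimethylcyclohexa-2,4-dienone carrying a silyloxybutyl side chain, by desilylation, oxidation and hydrolysis of both enol ethers.
3. That dienone comes from a four-to-six ring expansion of 3-ethoxy-4,4-dimethylcyclobutenone with a methyl ynol ether (vinylketene, [2+2], second ring opening, 6π closure).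
4. Enabling feature: the cyclohexadienone ring carries oxygen on alternate carbons C1, C3 and C5, and C4, between C3 and C5, is quaternary (two methyl groups). The ring is thus a crossed trimer of three ketene units that cannot aromatise, so the electrocyclic product of a benzannulation is the filicinic ring itself.
5. Ring order: cyclobutenone (dimethylketene + ethoxyacetylene), then the six-membered trione ring. The arene is bought as 5-methoxyresorcinol and dressed by two directed lithiations.

Key step: step 4

Remark: the target has no stereocentre (its only sp3 ring carbon carries two methyl groups), so it is achiral and no enantiocontrol is needed. The carbinol centre carried as a racemate from step 2 to step 5 is erased in step 6. The enolised triketone is written in the tautomer of the given structure.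

**Step 1**
Reactants: 1 ethoxyacetylene; 2 2-methylpropanoyl chloride
Product: 4 3-ethoxy-4,4-dimethylcyclobut-2-en-1-one, via dimethylketene 3 (not isolated)
Conditions: Et3N, Et2O, 0 °C → reflux
Reagents that add atoms: none
Why: dehydrochlorination should give dimethylketene, which adds to the ynol ether in a ketene–alkyne [2+2] cycloaddition with the carbonyl carbon bonding to the unsubstituted alkyne carbon, a known way to this cyclobutenone.

**Step 2**
Reactants: 5 2-chloro-1,1-dimethoxyethane; 6 butanal
Product: 8 rac-1-methoxyhex-1-yn-3-ol, via lithium methoxyacetylide 7 (not isolated)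
Conditions: LiNEt2 (3 equiv, from Et2NH/n-BuLi), THF, 0 °C; then 6, −78 → 0 °C; aq. NH4Cl
Reagents that add atoms: none
Why: twofold elimination (MeOH, HCl) and deprotonation of the chloroacetal should give the methoxyacetylide, which adds 1,2 to the aldehyde (acetylide addition); the carbinol centre is racemic on purpose because it becomes the side-chain carbonyl.

**Step 3**
Reactants: 8 rac-1-methoxyhex-1-yn-3-ol
Product: 9 rac-tert-butyl[(1-methoxyhex-1-yn-3-yl)oxy]dimethylsilane
Conditions: TBSCl, imidazole, DMF, 0 °C → rt
Reagents that add atoms: tert-butyldimethylsilyl chloride, CC(C)(C)[Si](C)(C)Cl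
Why: standard silylation under basic conditions, which the acid-sensitive ynol ether tolerates, masks the hydroxyl group that would otherwise trap the ketenes of step 4.

**Step 4**
Reactants: 4 3-ethoxy-4,4-dimethylcyclobut-2-en-1-one; 9 rac-tert-butyl[(1-methoxyhex-1-yn-3-yl)oxy]dimethylsilane
Product: 13 rac-2-[1-(tert-butyldimethylsilyloxy)butyl]-5-ethoxy-3-methoxy-6,6-dimethylcyclohexa-2,4-dien-1-one, via vinylketene 10 (not isolated), via alkenylcyclobutenone 11 (not isolated), via dienylketene 12 (not isolated)
Conditions: 9 (2 equiv), toluene (1 M), 120 °C, sealed tube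
Reagents that add atoms: none
Why: Proposed new method: thermal 4π-electrocyclic opening of 4 should give vinylketene 10, whose ketene C=C adds [2+2] to the electron-rich alkyne 9 (carbonyl carbon to the alkyne carbon β to OMe) to give 11; a second, reversible 4π opening gives the E-dienylketene 12, which closes by thermal 6π-electrocyclisation (ketene carbon onto the Me2C= terminus), so the four-membered ring of 4 grows by the two alkyne carbons into the six-membered ring of 13. The closest known reaction type is the Danheiser benzannulation of cyclobutenones with alkoxy- and siloxyalkynes, together with the known thermal recyclisation of dienylketenes to 6,6-disubstituted cyclohexa-2,4-dienones; new is the 4,4-dialkyl-3-alkoxycyclobutenone, whose quaternary carbon forbids the final tautomerisation to a phenol, so the sequence stops at the filicinic oxidation level. No stereocentre is created (the quaternary carbon bears two methyl groups; the silyloxy carbinol centre of 9 is carried through as a racemate). The selectivity needed is capture of 10 by 9 faster than its unimolecular 1,5-hydrogen shift from the cis-methyl group (to a dienal) or its dimerisation; 10 is a monosubstituted ketene, the most reactive class towards ynol ethers, 9 is used in excess at high concentration, and a methyl ynol ether cannot lose an alkene by retro-ene reaction at this temperature. The regiochemistry follows from the polarisation of the ynol ether and puts oxygen on alternate ring carbons.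

**Step 5**
Reactants: 13 rac-2-[1-(tert-butyldimethylsilyloxy)butyl]-5-ethoxy-3-methoxy-6,6-dimethylcyclohexa-2,4-dien-1-one
Product: 14 rac-5-ethoxy-2-(1-hydroxybutyl)-3-methoxy-6,6-dimethylcyclohexa-2,4-dien-1-one
Conditions: TBAF, THF, 0 °C
Reagents that add atoms: none
Why: fluoride desilylation should free the allylic carbinol while both alkyl enol ethers stay in place, which keeps the side chain from the aldol-type decay expected of a free 2-(hydroxyalkyl)-1,3-dione.

**Step 6**
Reactants: 14 rac-5-ethoxy-2-(1-hydroxybutyl)-3-methoxy-6,6-dimethylcyclohexa-2,4-dien-1-one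
Product: 15 2-butanoyl-5-ethoxy-3-methoxy-6,6-dimethylcyclohexa-2,4-dien-1-one
Conditions: Dess–Martin periodinane, CH2Cl2, 0 °C → rt
Reagents that add atoms: none
Why: Dess–Martin oxidation of the secondary allylic alcohol should give the butanoyl group and remove the only stereocentre.

**Step 7**
Reactants: 15 2-butanoyl-5-ethoxy-3-methoxy-6,6-dimethylcyclohexa-2,4-dien-1-one
Product: 16 2-butanoyl-3,5-dihydroxy-4,4-dimethylcyclohexa-2,5-dien-1-one (butyrylfilicinic acid)
Conditions: 2 M aq. HCl, THF, 40 °C
Reagents that add atoms: water, O
Why: acid hydrolysis of the two vinylogous esters (addition–elimination of water) should give the stable enolised β-triketone.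

**Step 8**
Reactants: 17 5-methoxybenzene-1,3-diol
Product: 18 1-methoxy-3,5-bis(methoxymethoxy)benzene
Conditions: MOMCl, i-Pr2NEt, CH2Cl2, 0 °C → rt
Reagents that add atoms: chloromethyl methyl ether, COCCl
Why: O-alkylation of both phenols installs acetal groups that protect and also direct the two lithiations.

**Step 9**
Reactants: 18 1-methoxy-3,5-bis(methoxymethoxy)benzene
Product: 20 4-methoxy-2,6-bis(methoxymethoxy)benzaldehyde, via aryllithium 19 (not isolated)
Conditions: n-BuLi, TMEDA, THF, 0 °C; DMF, −78 °C → rt; aq. NH4Cl
Reagents that add atoms: N,N-dimethylformamide, CN(C)C=O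
Why: directed ortho-metalation should occur at the carbon between the two MOM ethers, the stronger directing groups, and formylation of the aryllithium places the future bridge carbon between the two protected phenols.

**Step 10**
Reactants: 20 4-methoxy-2,6-bis(methoxymethoxy)benzaldehyde
Product: 23 3-butanoyl-4-methoxy-2,6-bis(methoxymethoxy)benzaldehyde, via lithium amino alkoxide 21 (not isolated), via ring-lithiated amino alkoxide 22 (not isolated)
Conditions: LiN(Me)CH2CH2NMe2 (from the amine/n-BuLi), THF, −20 °C; n-BuLi, −20 °C; N-methoxy-N-methylbutanamide, −78 → 0 °C; aq. NH4Cl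
Reagents that add atoms: N-methoxy-N-methylbutanamide, CCCC(=O)N(C)OC
Why: in situ protection of the formyl group as an α-amino alkoxide allows directed ortho-metalation at the only ring C–H positions (equivalent, each between OMOM and OMe), and acylation with the Weinreb amide followed by work-up should release ketone and aldehyde together.

**Step 11**
Reactants: 16 2-butanoyl-3,5-dihydroxy-4,4-dimethylcyclohexa-2,5-dien-1-one; 23 3-butanoyl-4-methoxy-2,6-bis(methoxymethoxy)benzaldehyde
Product: 25 2-butanoyl-6-{[3-butanoyl-4-methoxy-2,6-bis(methoxymethoxy)phenyl]methyl}-3,5-dihydroxy-4,4-dimethylcyclohexa-2,5-dien-1-one, via Knoevenagel alkylidene 24 (not isolated)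
Conditions: Hantzsch ester (1.2 equiv), L-proline (20 mol %), CH2Cl2, rt
Reagents that add atoms: none
Why: in this organocatalytic three-component reductive alkylation the only nucleophilic ring carbon of 16 condenses with the formyl group (the hindered aryl ketone does not compete), and Hantzsch ester transfer hydrogenation of the electron-poor alkylidene should give the CH2 bridge without the homodimers of a formaldehyde coupling.

**Step 12**
Reactants: 25 2-butanoyl-6-{[3-butanoyl-4-methoxy-2,6-bis(methoxymethoxy)phenyl]methyl}-3,5-dihydroxy-4,4-dimethylcyclohexa-2,5-dien-1-one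
Product: 26 2-butanoyl-6-[(3-butanoyl-2,6-dihydroxy-4-methoxyphenyl)methyl]-3,5-dihydroxy-4,4-dimethylcyclohexa-2,5-dien-1-one (target)
Conditions: HCl (1.25 M in MeOH), 0 °C → rt
Reagents that add atoms: none
Why: acid-catalysed acetal exchange with methanol should remove both MOM groups under conditions mild enough for the aryl methyl ether, the enolised triketone and the methylene bridge.

**Compound list**
1 | ethoxyacetylene | CCOC#C | starting material
2 | 2-methylpropanoyl chloride | CC(C)C(=O)Cl | starting material
3 | dimethylketene (formed in the flask) | CC(C)=C=O | intermediate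
4 | 3-ethoxy-4,4-dimethylcyclobut-2-en-1-one | CCOC1=CC(=O)C1(C)C | intermediate
5 | 2-chloro-1,1-dimethoxyethane | COC(CCl)OC | starting material
6 | butanal | CCCC=O | starting material
7 | lithium methoxyacetylide (formed in the flask) | [Li]C#COC | intermediate
8 | rac-1-methoxyhex-1-yn-3-ol | CCCC(O)C#COC | intermediate
9 | rac-tert-butyl[(1-methoxyhex-1-yn-3-yl)oxy]dimethylsilane | CCCC(O[Si](C)(C)C(C)(C)C)C#COC | intermediate
10 | 3-ethoxy-4-methylpenta-1,3-dien-1-one (vinylketene, formed in the flask) | CCOC(C=C=O)=C(C)C | intermediate
11 | 2-[1-(tert-butyldimethylsilyloxy)butyl]-4-(1-ethoxy-2-methylprop-1-en-1-yl)-3-methoxycyclobut-2-en-1-one (racemic diastereomer mixture, formed in the flask) | CCCC(O[Si](C)(C)C(C)(C)C)C1=C(OC)C(C(OCC)=C(C)C)C1=O | intermediate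
12 | rac-(3E)-2-[1-(tert-butyldimethylsilyloxy)butyl]-5-ethoxy-3-methoxy-6-methylhepta-1,3,5-trien-1-one (dienylketene, formed in the flask) | CCCC(O[Si](C)(C)C(C)(C)C)C(=C=O)/C(OC)=C\C(OCC)=C(C)C | intermediate
13 | rac-2-[1-(tert-butyldimethylsilyloxy)butyl]-5-ethoxy-3-methoxy-6,6-dimethylcyclohexa-2,4-dien-1-one | CCCC(O[Si](C)(C)C(C)(C)C)C1=C(OC)C=C(OCC)C(C)(C)C1=O | intermediate
14 | rac-5-ethoxy-2-(1-hydroxybutyl)-3-methoxy-6,6-dimethylcyclohexa-2,4-dien-1-one | CCCC(O)C1=C(OC)C=C(OCC)C(C)(C)C1=O | intermediate
15 | 2-butanoyl-5-ethoxy-3-methoxy-6,6-dimethylcyclohexa-2,4-dien-1-one | CCCC(=O)C1=C(OC)C=C(OCC)C(C)(C)C1=O | intermediate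
16 | 2-butanoyl-3,5-dihydroxy-4,4-dimethylcyclohexa-2,5-dien-1-one (butyrylfilicinic acid) | CCCC(=O)C1=C(O)C(C)(C)C(O)=CC1=O | intermediate
17 | 5-methoxybenzene-1,3-diol | COc1cc(O)cc(O)c1 | starting material
18 | 1-methoxy-3,5-bis(methoxymethoxy)benzene | COCOc1cc(OC)cc(OCOC)c1 | intermediate
19 | [4-methoxy-2,6-bis(methoxymethoxy)phenyl]lithium (formed in the flask) | [Li]c1c(OCOC)cc(OC)cc1OCOC | intermediate
20 | 4-methoxy-2,6-bis(methoxymethoxy)benzaldehyde | COCOc1cc(OC)cc(OCOC)c1C=O | intermediate
21 | lithium {[2-(dimethylamino)ethyl](methyl)amino}[4-methoxy-2,6-bis(methoxymethoxy)phenyl]methanolate (formed in the flask) | [Li]OC(N(C)CCN(C)C)c1c(OCOC)cc(OC)cc1OCOC | intermediate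
22 | 3-lithio derivative of 21 (lithium on the ring carbon between OMOM and OMe, formed in the flask) | [Li]OC(N(C)CCN(C)C)c1c(OCOC)cc(OC)c([Li])c1OCOC | intermediate
23 | 3-butanoyl-4-methoxy-2,6-bis(methoxymethoxy)benzaldehyde | CCCC(=O)c1c(OC)cc(OCOC)c(C=O)c1OCOC | intermediate
24 | 2-butanoyl-6-{[3-butanoyl-4-methoxy-2,6-bis(methoxymethoxy)phenyl]methylidene}-3-hydroxy-4,4-dimethylcyclohex-2-ene-1,5-dione (formed in the flask) | CCCC(=O)C1=C(O)C(C)(C)C(=O)C(=Cc2c(OCOC)cc(OC)c(C(=O)CCC)c2OCOC)C1=O | intermediate
25 | 2-butanoyl-6-{[3-butanoyl-4-methoxy-2,6-bis(methoxymethoxy)phenyl]methyl}-3,5-dihydroxy-4,4-dimethylcyclohexa-2,5-dien-1-one | CCCC(=O)C1=C(O)C(C)(C)C(O)=C(Cc2c(OCOC)cc(OC)c(C(=O)CCC)c2OCOC)C1=O | intermediate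
26 | 2-butanoyl-6-[(3-butanoyl-2,6-dihydroxy-4-methoxyphenyl)methyl]-3,5-dihydroxy-4,4-dimethylcyclohexa-2,5-dien-1-one (achiral) | CCCC(=O)C1=C(O)C(C)(C)C(O)=C(Cc2c(O)cc(OC)c(C(=O)CCC)c2O)C1=O | target

**Step count**
Total: 12 steps. Longest linear sequence: 8 steps (2, 3, 4, 5, 6, 7, 11, 12).

**Steps most likely to fail**

1. Step 4 (proposed new method). The ring opening of 4 may need forcing temperatures, and the vinylketene may then escape by a 1,5-hydrogen shift from the methyl group cis to the ketene, or by dimerisation, before the ynol ether captures it. The fallback uses known chemistry and gives up the ring growth in favour of dearomatisation of an arene. It sets out from no intermediate of the line (compounds 1–15 are bypassed; commercial phloroglucinol and butanoyl chloride are new starting materials) and comes back to the route at 16. Friedel–Crafts acylation of phloroglucinol (butanoyl chloride, AlCl3, PhNO2/CH2Cl2) should give 1-(2,4,6-trihydroxyphenyl)butan-1-one F1. Twofold C-methylation of F1 at one ring carbon (MeI, NaOMe, MeOH, 0 °C → rt), the classical way to acylfilicinic acids, should then give 16.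

2. Step 11. The condensation may stall at the aldehyde flanked by two ortho substituents, or a second molecule of 16 may add to alkylidene 24 faster than hydride is transferred. The fallback sets out from 23 (with 16 as partner) and comes back at 25. Chemoselective reduction of the formyl group beside the hindered aryl ketone (NaBH4, MeOH, −20 °C) should give 1-[3-(hydroxymethyl)-6-methoxy-2,4-bis(methoxymethoxy)phenyl]butan-1-one F2. Dehydrative C-benzylation of 16 with F2 through the trialkoxy-stabilised benzylic cation (hexafluoroisopropanol, rt, or cat. Sc(OTf)3 in MeNO2) should then give 25, so the bridge is made by alkylation instead of condensation and reduction.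

3. Step 10. Masking of the formyl group may be incomplete so that butyllithium adds to it, or lithiation of the crowded amino alkoxide may be slow. The fallback sets out from 20 and comes back at 23 with a stable protecting group in place of the transient one. Acetalisation (HC(OMe)3, PPTS, MeOH) should give 2-(dimethoxymethyl)-5-methoxy-1,3-bis(methoxymethoxy)benzene F3. Lithiation between OMOM and OMe (n-BuLi, THF, 0 °C) and acylation with N-methoxy-N-methylbutanamide should give 1-[3-(dimethoxymethyl)-6-methoxy-2,4-bis(methoxymethoxy)phenyl]butan-1-one F4. Selective hydrolysis of the electron-rich benzylic acetal (wet silica gel with oxalic acid, rt), which the aryl MOM ethers should survive, should then give 23.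

**Further compounds**
F1 | step 4 | 1-(2,4,6-trihydroxyphenyl)butan-1-one | CCCC(=O)c1c(O)cc(O)cc1O
F2 | step 11 | 1-[3-(hydroxymethyl)-6-methoxy-2,4-bis(methoxymethoxy)phenyl]butan-1-one | CCCC(=O)c1c(OC)cc(OCOC)c(CO)c1OCOC
F3 | step 10 | 2-(dimethoxymethyl)-5-methoxy-1,3-bis(methoxymethoxy)benzene | COCOc1cc(OC)cc(OCOC)c1C(OC)OC
F4 | step 10 | 1-[3-(dimethoxymethyl)-6-methoxy-2,4-bis(methoxymethoxy)phenyl]butan-1-one | CCCC(=O)c1c(OC)cc(OCOC)c(C(OC)OC)c1OCOC
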